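A smaller charge has given the larger share of Pdt so far: at 75 min the larch run has turned 42.3% of its Sbt, and the ash run, with the same Ctl, 35.8%.

| flask | Sbt | Ctl | time |
|---|---|---|---|
| larch | 0.150 M | 7.50 × 10⁻⁴ M |  |
| elm | 0.150 M | 0.00150 M |  |
| ash | 0.220 M | 7.50 × 10⁻⁴ M |  |
| oak | 0.0500 M | 7.50 × 10⁻⁴ M | 75 min |

| run | time / min | [Pdt] / M |
|---|---|---|
| larch run | 2.7 | 0.0044 |
| larch run | 8.2 | 0.0158 |
| larch run | 16 | 0.0254 |
| larch run | 25 | 0.0363 |
| larch run | 35 | 0.0445 |
| larch run | 47 | 0.0507 |
| larch run | 61 | 0.0573 |
| larch run | 75 | 0.0635 |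
| elm run | 2.7 | 0.0111 |
| elm run | 8.2 | 0.0287 |
| elm run | 16 | 0.0488 |
| elm run | 25 | 0.0656 |
| elm run | 35 | 0.0762 |
| elm run | 47 | 0.0824 |
| elm run | 61 | 0.0898 |
| elm run | 75 | 0.0909 |
| ash run | 2.7 | 0.0065 |
| ash run | 8.2 | 0.0181 |
| ash run | 16 | 0.0345 |
| ash run | 25 | 0.0450 |
| ash run | 35 | 0.0572 |
| ash run | 47 | 0.0662 |
| ash run | 61 | 0.0733 |
| ash run | 75 | 0.0787 |

(readings scatter by 0.001 M)

- Overall: Sbt -> Pdt, with Ctl as catalyst.
- Constant volume, constant temperature.
- Bound and free are read together.
- An order is taken over about fifteen percent of the charge, up and down.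

1. apparent order in [Sbt] of the starting rate, round the charge of the larch run (the rate where two percent of its Sbt have turned into Pdt) (one fixed amount of Pdt, the same in the runs compared)
2. apparent order in [Ctl] of the starting rate, round the charge of the larch run (the rate where two percent of its Sbt have turned into Pdt)
3. Pdt in the oak run at 75 min, as a share of the Sbt charged

1. If each loss of Sbt ran through Ctl, the elm run, with twice the Ctl of the larch run, would at 35 min have had the exposure of 70.0 min in the larch run, which is shorter than 75 min, and it would stand lower. Yet the elm run reads 0.0762 M, more than the 0.0635 M of the larch run. That lead can be read in more than one way; this reckoning takes Ctl as intact and adds a loss of Sbt that is second order in c(Sbt) and needs no Ctl.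

2. The rates are then dc(Pdt)/dt = k·c(Sbt) and −dc(Sbt)/dt = k·c(Sbt) + (k/c×)·c(Sbt)·c(Sbt). Here k is a pseudo-first-order constant proportional to c(Ctl), and c× is the crossover level, the c(Sbt) at which both routes take Sbt equally. Integrated from a charge ch, c(Pdt) = c×·ln[1 + (ch/c×)·(1 − exp(−k·t))].

3. As a trial, c× in the elm run equals its charge. Its reading at 35 min then gives k = 0.0310 min⁻¹. In this reckoning both k and c× scale with Ctl, so at the Ctl of the larch and oak runs k = 0.0155 min⁻¹ and the crossover level c× is 0.0750 M. For the larch run at 75 min the formula gives 0.0649 M, which is 1.35 scatter widths from the reading.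

4. The reckoned oak curve starts with slope 7.75 × 10⁻⁴ M min⁻¹, the second route then running at 0.667 of the catalysed one. Its slope first falls on a time scale of 38.7 min, and the formula runs towards a level of 0.0383 M. At 75 min the formula gives 0.0283 M, which is 56.6% of the charge.

The forecast gives 0.57, 1.1 and 50%, holding that “the catalyst is dying with time”, whereas this reckoning keeps Ctl intact and stands higher.

The oak run gives 57.5% at 75 min, a little above the reckoned 56.6%. Round the charge of the larch run the starting orders are 0.67 in Sbt, below the order 1 of the rate in step 2, and 1.0 in Ctl.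

    Ctl + Sbt → Pdt + Ctl (40.74 M⁻¹ min⁻¹)
    2 Sbt → G (0.5412 M⁻¹ min⁻¹)
    2 Sbt ⇌ Sbt2, settled at all times (9.190 M⁻¹)

The step to G moves the readings by 30 in units of the scatter (root mean square). The ash charge stands at 2.93 of c×, and the formula, turned round, puts its quarter of that charge as Pdt at 29.7 min, earlier than the 33.1 min the ash run takes.

The readings come from a simulation for substances that don't exist; noise was put on by code.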